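## The problem

Gnetumontanin B (32) is a stilbene trimer made of two trans-2,3-diaryl-2,3-dihydrobenzofurans that share ring B. The outer ring (O1′, C2′, C3′) is fused to ring B at C2B and C3B. Ring B is also the C2 aryl group of the inner ring (O1, C2, C3), which is fused to resorcinol ring A carrying the (E)-4-hydroxystyryl group at C6.

The four stereocentres form two pairs, (2S,3S) and (2′S,3′S), separated by the flat ring B. Within a pair C3 dictates C2, because the trans ring is the favoured outcome of closure both kinetically and thermodynamically. Between the pairs there is no dependable transmission, so each ring needs its own source of absolute configuration.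

Both C2–O bonds are benzylic ethers whose aryl groups carry ortho and para oxygen, so they ionise under acid. The stilbene must stay E, and the nine phenols are oxidation-prone and must stay masked to the end. In rings A and B the carbon that bears C3 (or C3′) lies between two oxygen-bearing carbons, a position electrophilic substitution does not reach.

The enabling feature is that C2′ is bonded only to O1′, C3′, its own aryl group and hydrogen. It can therefore be delivered as one benzylidene carbon across the four-atom unit O–C2B–C3B–C3′ of a ring B ortho-quinone methide. C2 of the inner ring has the same environment with ring B as its aryl group, so a one-carbon handle at C1B allows the operation to be repeated.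

## Retrosynthesis

**Phenol masks (32 from 31).** The nine O–CH3 bonds are cut last. Methyl is the one phenol mask that survives n-BuLi, sulfinic acid, Cs2CO3, HBF4 and fluoride alike, and it keeps every aromatic building block commercial. The forward step must cleave nine ethers without permanently opening the two benzylic ring ethers. C3 and C3′ cannot epimerise, so a ring that opens reversibly should reclose to the same trans isomer.

**Inner ring (31 from 27 and 19).** C2–C3 and O1–C2 are cut together, so C2 leaves as the benzylic carbon of sulfonium salt 19 and O1–C7a–C3a–C3 as the quinone methide from sulfone 27. Cutting only O1–C2 would leave a 1,2-diaryl ethanol whose two centres need acyclic control. Cutting the ring B–C2 bond would require arylating a hindered ring carbon. The chosen cut removes a ring and two stereocentres at once; 27 is racemic and small, and 19 holds the finished outer ring. The forward reaction must be reagent-controlled, since the outer stereocentres are too far away to help.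

**Ylide precursor (19 from 18 from 17).** The C–S bond of 19 comes from benzylic alcohol 18 and sulfide 3; 18 comes from silyl ether 17 by O–Si cleavage. The handle is a bulky silyl ether through the ring-forming step so that it stays inert to base, ylide and sulfinate. The only demand is to avoid strong acid on the new ring ether.

**Outer ring, the central cut (17 from 13 and 5).** C2′–C3′ and O1′–C2′ are cut, giving racemic sulfone phenol 13 (latent ring B quinone methide) and chiral thiolanium salt 5 (latent benzylide). This single cut removes the ring and both stereocentres and leaves two pieces without fixed stereochemistry in the aromatic part. Alternatives such as arylation at C3′ or ether closure of a preformed diol leave the stereochemical problem unsolved. The forward step needs C-attack of the ylide at the exocyclic carbon, trans closure, and one ylide face.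

The sulfide antipode follows from the known behaviour of this ylide class toward aldehydes, where the (2R,5R) sulfide leads to (S,S)-stilbene oxides. The same ylide face and the same inversion place O, aryl, H and the new C–C bond identically at C2′. At C2′, however, the aryl group outranks C3′, whereas in the epoxide the neighbouring ring carbon outranks phenyl, so the descriptor changes. The 2′S ring therefore calls for the (2S,5S) sulfide.

**Chiral salt (5 from 3 and 4; 3 from 2 from 1).** The benzylic C–S bond is cut to commercial alcohol 4 and (2S,5S)-2,5-dimethylthiolane 3. The two ring C–S bonds of 3 are cut to bis-mesylate 2 of (2R,5R)-diol 1. The double displacement inverts both centres, so the (R,R) diol is required. C2 symmetry means S-alkylation gives a single salt.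

**Ring B sulfone (13 from 12 from 9 and 10; 9 from 8 from 7 from 6).** The C–S bond of 13 comes from a diarylmethanol and p-toluenesulfinic acid. The C3B–C3′ bond is cut by lithiation between the two ring oxygens of 9 and addition to aldehyde 10. This is the one position metalation reaches selectively. The phenol is masked as a tetrahydropyranyl acetal, because the sulfinic acid that installs the sulfone can also remove it. No stronger acid is needed, which matters because the benzylic silyl ether sits on a 2,4-dioxygenated ring and would ionise. Acetal 9 comes from aldehyde 6 by reduction, selective silylation and acetalisation.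

**Ring A sulfone (27 from 26 from 23 and 24; 23 from 21 and 22; 21 from 20).** The C–S bond is cut as for ring B. The carbinol C–C bond is cut to salicylaldehyde 23 and the Grignard reagent from bromide 24; no organolithium is then needed in the presence of the stilbene. The stilbene bond is cut by Suzuki–Miyaura coupling of bromide 21 with (E)-alkenylboronic acid 22. Bromide 21 comes from symmetrical 20 by chelation-controlled removal of one of two equivalent methyl groups, so the OH/OMe pattern of ring A needs no protecting group.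

## Roads not taken

**Alternative 1:** The cut is C2–C3 and C2′–C3′ of both rings at once, from bis(aryldiazoacetate) A1, in which each future C2 is the CH2 of a benzylic ether. Forward, the dirhodium tetracarboxylate Rh2(S-DOSP)4 decomposes both diazo groups and each carbene inserts into the neighbouring ether C–H bond to give diester A2.
- Merits: both rings and all four stereocentres arise in one catalytic step, and the chirality source is catalytic. In ring-forming economy and catalytic asymmetric induction this road is better than the chosen one.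
- Weak points: C3 and C3′ emerge as methyl carboxylates where the target has 3,5-dihydroxyphenyl groups. Replacing an ester by an aryl group at two hindered benzylic stereocentres has no direct, stereoretentive solution. Insertions of this type also tend to give the cis ring first, so both ester centres would need epimerisation. The second insertion happens in a molecule that already holds one new ring, so the two events may not be equally selective.
- Against it, the chosen plan delivers each C3 with its aryl group already attached and closes each ring directly as trans. It pays with two stoichiometric uses of a chiral sulfide and two separate annulations.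

**Alternative 2:** The cut runs through aromatic ring A itself. Styrylcyclobutenone A3 and siloxyalkyne A4 are heated and combine by a 4π-opening, [2+2], 4π-opening, 6π-closure cascade (Danheiser benzannulation) to give phenol A5.
- Merits: the substitution pattern of ring A (side chain between two differentiated oxygens, styryl para to it) is fixed by construction. C3 comes from an auxiliary-controlled aldol reaction, which is more predictable than an ylide face selection. In those two respects it is the safer road.
- Weak points: the step closes no dihydrofuran ring. The inner ring still has to be formed from A5 by displacement at the silyloxy carbon, which is likely ionising and makes the aldol-set carbinol centre irrelevant. A4 is a long linear construct that carries the complete outer ring through an ester-to-ynolate homologation next to an epimerisable α-aryl centre. The cascade needs prolonged heating of a substrate with an acid- and heat-sensitive benzylic ring ether. The outer ring itself is not addressed and would still need a method such as the one chosen here.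
- Against it, the chosen plan obtains the ring A pattern in four steps from a commercial 2,6-dioxygenated benzaldehyde and sets both inner stereocentres in the step that closes the ring. It relies on ylide facial selectivity in place of an auxiliary.

**Alternative 3:** The cut is the C3–C3a bond of the inner ring, made by a 1,2-aryl shift. Flavanone A6 is treated with PhI(OAc)2 and acid in trimethyl orthoformate; the ring A carbon migrates from the carbonyl carbon to C3 and the pyranone contracts to trans ester triflate A7.
- Merits: the contraction is an established reaction type that gives the trans ring directly. C2 is inherited from the flavanone. The triflate allows the stilbene to be attached last, which is a real advantage over carrying the stilbene through an annulation and the final deprotection.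
- Weak points: C3 again carries an ester where the target needs an aryl group. The hypervalent iodine oxidant meets the very electron-rich arenes and the benzylic ether of the outer ring. The flavanone C2, attached to an ortho,para-dioxygenated aryl group, can open by a retro-oxa-Michael reaction under the strongly acidic conditions and lose its configuration. The outer ring must already be present.
- Against it, the chosen plan has no ester-to-aryl problem and no oxidant. The late-stilbene idea is kept as the fallback for step 16.

Key step: step 9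

Assumption: the 2,5-dimethylthiolanium benzylide is taken to expose the same face to a quinone methide as it does to an aldehyde; the choice of the (2S,5S) sulfide rests on this.

Remark: the acetal carbon of 9, 11 and 12 and the carbinol or sulfonyl carbon of 12, 13, 26 and 27 are racemic; all are removed before or during ring formation.

## Route

Step 1
Reactants: 1 (2R,5R)-hexane-2,5-diol
Product: 2 (2R,5R)-hexane-2,5-diyl dimethanesulfonate
Conditions: MsCl, Et3N, CH2Cl2, 0 °C
Reagents that add atoms: methanesulfonyl chloride, CS(=O)(=O)Cl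
Why: O-Sulfonylation of both secondary alcohols; no bond to a stereocentre is broken, so both centres stay R.

Step 2
Reactants: 2 (2R,5R)-hexane-2,5-diyl dimethanesulfonate
Product: 3 (2S,5S)-2,5-dimethylthiolane
Conditions: Na2S·9H2O, EtOH, 20 → 50 °C; distillation
Reagents that add atoms: sodium sulfide, [Na+].[Na+].[S-2]
Why: Double SN2 thioetherification, the second displacement being a 5-exo-tet closure; each carbon is inverted once, so the (R,R) bis-mesylate should give the (S,S) C2-symmetric sulfide.

Step 3
Reactants: 3 (2S,5S)-2,5-dimethylthiolane; 4 (2,4-dimethoxyphenyl)methanol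
Product: 5 (2S,5S)-1-[(2,4-dimethoxyphenyl)methyl]-2,5-dimethylthiolan-1-ium tetrafluoroborate
Conditions: HBF4·OEt2, CH2Cl2, 0 °C → rt; Et2O trituration
Reagents that add atoms: tetrafluoroboric acid (diethyl ether complex), [H+].F[B-](F)(F)F
Why: Acid-mediated S-alkylation of a sulfide by an electron-rich benzylic alcohol (SN1 through the 2,4-dimethoxybenzyl cation, water as by-product); the two sulfur lone pairs of the C2-symmetric sulfide are equivalent, so a single salt should form.

Step 4
Reactants: 6 2-hydroxy-4-methoxybenzaldehyde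
Product: 7 2-(hydroxymethyl)-5-methoxyphenol
Conditions: NaBH4, MeOH, 0 °C; pH 7 work-up
Reagents that add atoms: none
Why: Hydride reduction of the aldehyde; a neutral work-up is used because the product is an acid-sensitive hydroxybenzyl alcohol.

Step 5
Reactants: 7 2-(hydroxymethyl)-5-methoxyphenol
Product: 8 5-methoxy-2-({[tri(propan-2-yl)silyl]oxy}methyl)phenol
Conditions: TIPSCl (1.05 equiv), imidazole, CH2Cl2, 0 °C
Reagents that add atoms: chlorotri(propan-2-yl)silane, CC(C)[Si](Cl)(C(C)C)C(C)C
Why: Imidazole-promoted silylation; the primary benzylic hydroxyl should react faster with the bulky chlorosilane than the hydrogen-bonded phenol, which stays free for step 6.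

Step 6
Reactants: 8 5-methoxy-2-({[tri(propan-2-yl)silyl]oxy}methyl)phenol
Product: 9 {[4-methoxy-2-(oxan-2-yloxy)phenyl]methoxy}tri(propan-2-yl)silane
Conditions: 3,4-dihydro-2H-pyran, PPTS (cat.), CH2Cl2, rt
Reagents that add atoms: 3,4-dihydro-2H-pyran, C1=COCCC1
Why: Acid-catalysed tetrahydropyranylation of the phenol under a buffer-strength acid that the electron-rich benzylic silyl ether tolerates; the acetal directs the lithiation and is later removed by the sulfinic acid itself.

Step 7
Reactants: 9 {[4-methoxy-2-(oxan-2-yloxy)phenyl]methoxy}tri(propan-2-yl)silane; 10 3,5-dimethoxybenzaldehyde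
Product: 12 (3,5-dimethoxyphenyl)[6-methoxy-2-(oxan-2-yloxy)-3-({[tri(propan-2-yl)silyl]oxy}methyl)phenyl]methanol, via aryllithium 11 (not isolated)
Conditions: n-BuLi, THF, −20 → 0 °C; then 10, −78 °C → rt; aq. NH4Cl
Reagents that add atoms: none
Why: Directed ortho-metalation at the only ring position flanked by two oxygen donors (acetal and methoxy), then 1,2-addition of aryllithium 11 to the aldehyde; the carbinol centre is racemic and is erased in step 9.

Step 8
Reactants: 12 (3,5-dimethoxyphenyl)[6-methoxy-2-(oxan-2-yloxy)-3-({[tri(propan-2-yl)silyl]oxy}methyl)phenyl]methanol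
Product: 13 2-[(3,5-dimethoxyphenyl)(4-methylbenzenesulfonyl)methyl]-3-methoxy-6-({[tri(propan-2-yl)silyl]oxy}methyl)phenol
Conditions: p-TolSO2H (3 equiv, freshly liberated from p-TolSO2Na), CH2Cl2, 0 °C → rt; pH 7 work-up
Reagents that add atoms: 4-methylbenzenesulfinic acid, Cc1ccc(S(=O)O)cc1
Why: SN1 substitution of the doubly ortho-oxygenated diarylmethanol by sulfinate (attack through sulfur) gives the sulfone. The same acid should transfer the tetrahydropyranyl group to a second sulfinate as a 2-sulfonyloxane, freeing the phenol without a stronger acid that would ionise the benzylic silyl ether.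

Step 9
Reactants: 13 2-[(3,5-dimethoxyphenyl)(4-methylbenzenesulfonyl)methyl]-3-methoxy-6-({[tri(propan-2-yl)silyl]oxy}methyl)phenol; 5 (2S,5S)-1-[(2,4-dimethoxyphenyl)methyl]-2,5-dimethylthiolan-1-ium tetrafluoroborate
Product: 17 {[(2S,3S)-2-(2,4-dimethoxyphenyl)-3-(3,5-dimethoxyphenyl)-4-methoxy-2,3-dihydro-1-benzofuran-7-yl]methoxy}tri(propan-2-yl)silane, via ring B ortho-quinone methide 14 (not isolated), via thiolanium benzylide 15 (not isolated), via betaine 16 (not isolated)
Conditions: Cs2CO3 (3 equiv), 5 (1.3 equiv), CH2Cl2/MeCN, 0 °C → rt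
Reagents that add atoms: none
Why: Cs2CO3 deprotonates phenol 13, which expels sulfinate to give quinone methide 14, and reversibly deprotonates salt 5 to benzylide 15. The ylide carbon adds to the exocyclic carbon of 14, driven by rearomatisation of ring B, forming C2′–C3′ in betaine 16; the phenoxide then displaces the sulfide at C2′ with inversion, closing O1′–C2′ in a 5-exo-tet substitution and returning sulfide 3. The closest known reaction type is the Cs2CO3-mediated formal [4+1] annulation of quinone methides from 2-(sulfonylalkyl)phenols with carbonyl-stabilised sulfonium ylides to trans-2,3-dihydrobenzofurans; benzylidene transfer from 2,5-dimethylthiolanium salts is known from the asymmetric epoxidation of aldehydes. C2′ is controlled by the salt: it gives one ylide, whose aryl group turns away from the ring and whose face next to the cis methyl group is blocked, so attack on the open face followed by inversion should give 2′S from the (2S,5S) sulfide. C3′ is set relative to C2′ in the C–C bond-forming step through the open transition state that keeps the two aryl groups apart, and the anti-periplanar closure reads this out as trans. Trans is also the more stable ring, so partial SN1 closure at the electron-rich C2′ leads to the same diastereomer. The step needs C-attack on 14 to win over O-benzylation of the phenoxide by 5. The hindered, doubly ortho-substituted phenoxide, its fast unimolecular loss of sulfinate and the reversible sulfinate adduct acting as a reservoir for 14 should secure this.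

Step 10
Reactants: 17 {[(2S,3S)-2-(2,4-dimethoxyphenyl)-3-(3,5-dimethoxyphenyl)-4-methoxy-2,3-dihydro-1-benzofuran-7-yl]methoxy}tri(propan-2-yl)silane
Product: 18 [(2S,3S)-2-(2,4-dimethoxyphenyl)-3-(3,5-dimethoxyphenyl)-4-methoxy-2,3-dihydro-1-benzofuran-7-yl]methanol
Conditions: TBAF, THF, 0 °C → rt
Reagents that add atoms: none
Why: Fluoride cleavage of the silyl ether under conditions that leave the benzylic ring ether alone; the alcohol is the intended point for enantiomeric enrichment by recrystallisation.

Step 11
Reactants: 18 [(2S,3S)-2-(2,4-dimethoxyphenyl)-3-(3,5-dimethoxyphenyl)-4-methoxy-2,3-dihydro-1-benzofuran-7-yl]methanol; 3 (2S,5S)-2,5-dimethylthiolane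
Product: 19 (2S,5S)-1-{[(2S,3S)-2-(2,4-dimethoxyphenyl)-3-(3,5-dimethoxyphenyl)-4-methoxy-2,3-dihydro-1-benzofuran-7-yl]methyl}-2,5-dimethylthiolan-1-ium tetrafluoroborate
Conditions: 3 (2 equiv), HBF4·OEt2 (1.0 equiv), CH2Cl2, −40 → 0 °C; Et2O trituration
Reagents that add atoms: tetrafluoroboric acid (diethyl ether complex), [H+].F[B-](F)(F)F
Why: Same acid-mediated S-alkylation as step 3; the ortho,para-dioxygenated primary benzylic alcohol should ionise more readily than the ring ether is protonated, and excess sulfide captures the cation. One equivalent of acid is consumed, so the medium ends neutral.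

Step 12
Reactants: 20 4-bromo-2,6-dimethoxybenzaldehyde
Product: 21 4-bromo-2-hydroxy-6-methoxybenzaldehyde
Conditions: BCl3 (1.2 equiv), CH2Cl2, −78 → 0 °C; H2O
Reagents that add atoms: none
Why: Chelation-controlled mono-demethylation; BCl3 bound to the aldehyde cleaves one ortho methyl ether, and the resulting boron chelate protects the second.

Step 13
Reactants: 21 4-bromo-2-hydroxy-6-methoxybenzaldehyde; 22 [(E)-2-(4-methoxyphenyl)ethenyl]boronic acid
Product: 23 2-hydroxy-6-methoxy-4-[(E)-2-(4-methoxyphenyl)ethenyl]benzaldehyde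
Conditions: Pd(PPh3)4 (cat.), K2CO3, 1,4-dioxane/H2O, 85 °C
Reagents that add atoms: none
Why: Suzuki–Miyaura coupling of an aryl bromide activated by the para formyl group with an (E)-alkenylboronic acid; transmetalation and reductive elimination retain the alkene geometry.

Step 14
Reactants: 23 2-hydroxy-6-methoxy-4-[(E)-2-(4-methoxyphenyl)ethenyl]benzaldehyde; 24 1-bromo-3,5-dimethoxybenzene
Product: 26 2-[(3,5-dimethoxyphenyl)(hydroxy)methyl]-3-methoxy-5-[(E)-2-(4-methoxyphenyl)ethenyl]phenol, via Grignard reagent 25 (not isolated)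
Conditions: 24 (3 equiv), Mg, THF, rt → 40 °C; then 23, 0 °C → rt; aq. NH4Cl; used crude
Reagents that add atoms: none
Why: Grignard addition to a salicylaldehyde; the first equivalent forms the magnesium phenoxide and the second adds to the chelated aldehyde. The carbinol centre is racemic and is erased in step 16.

Step 15
Reactants: 26 2-[(3,5-dimethoxyphenyl)(hydroxy)methyl]-3-methoxy-5-[(E)-2-(4-methoxyphenyl)ethenyl]phenol
Product: 27 2-[(3,5-dimethoxyphenyl)(4-methylbenzenesulfonyl)methyl]-3-methoxy-5-[(E)-2-(4-methoxyphenyl)ethenyl]phenol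
Conditions: p-TolSO2H (1.5 equiv), CH2Cl2, 0 °C
Reagents that add atoms: 4-methylbenzenesulfinic acid, Cc1ccc(S(=O)O)cc1
Why: SN1 substitution of the ortho-hydroxy diarylmethanol by sulfinic acid, through the quinone methide or its protonated form; this weak acid should not protonate the stilbene.

Step 16
Reactants: 27 2-[(3,5-dimethoxyphenyl)(4-methylbenzenesulfonyl)methyl]-3-methoxy-5-[(E)-2-(4-methoxyphenyl)ethenyl]phenol; 19 (2S,5S)-1-{[(2S,3S)-2-(2,4-dimethoxyphenyl)-3-(3,5-dimethoxyphenyl)-4-methoxy-2,3-dihydro-1-benzofuran-7-yl]methyl}-2,5-dimethylthiolan-1-ium tetrafluoroborate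
Product: 31 (2S,3S)-2-[(2S,3S)-2-(2,4-dimethoxyphenyl)-3-(3,5-dimethoxyphenyl)-4-methoxy-2,3-dihydro-1-benzofuran-7-yl]-3-(3,5-dimethoxyphenyl)-4-methoxy-6-[(E)-2-(4-methoxyphenyl)ethenyl]-2,3-dihydro-1-benzofuran, via ring A ortho-quinone methide 28 (not isolated), via thiolanium benzylide 29 (not isolated), via betaine 30 (not isolated)
Conditions: 27 (1.5 equiv), Cs2CO3 (4 equiv), CH2Cl2/MeCN, 0 °C → rt
Reagents that add atoms: none
Why: Same formal [4+1] annulation as step 9: Cs2CO3 forms quinone methide 28 and benzylide 29, C2–C3 forms by conjugate addition, and O1–C2 by 5-exo-tet displacement of the sulfide in betaine 30. The (2S,5S) thiolanium again selects the ylide face that gives 2S after inversion, and anti closure gives the trans 3S centre. The remote outer ring should not override this reagent control, and material from the minor enantiomer of 19 becomes a separable diastereomer.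

Step 17
Reactants: 31 (2S,3S)-2-[(2S,3S)-2-(2,4-dimethoxyphenyl)-3-(3,5-dimethoxyphenyl)-4-methoxy-2,3-dihydro-1-benzofuran-7-yl]-3-(3,5-dimethoxyphenyl)-4-methoxy-6-[(E)-2-(4-methoxyphenyl)ethenyl]-2,3-dihydro-1-benzofuran
Product: 32 gnetumontanin B, (2S,3S)-2-[(2S,3S)-2-(2,4-dihydroxyphenyl)-3-(3,5-dihydroxyphenyl)-4-hydroxy-2,3-dihydro-1-benzofuran-7-yl]-3-(3,5-dihydroxyphenyl)-6-[(E)-2-(4-hydroxyphenyl)ethenyl]-2,3-dihydro-1-benzofuran-4-ol
Conditions: BBr3 (excess), CH2Cl2, −78 → 0 °C; MeOH, then H2O
Reagents that add atoms: none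
Why: Lewis-acid cleavage of the nine aryl methyl ethers (bromide attacks the methyl group of each boron-bound ether). C3 and C3′ are not epimerisable, so reversible opening of a benzylic ring C–O bond should reclose to the same trans ring.

## Compound list

1 | (2R,5R)-hexane-2,5-diol | C[C@@H](O)CC[C@@H](C)O | starting material
2 | (2R,5R)-hexane-2,5-diyl dimethanesulfonate | C[C@@H](OS(C)(=O)=O)CC[C@@H](C)OS(C)(=O)=O | intermediate
3 | (2S,5S)-2,5-dimethylthiolane | C[C@H]1CC[C@H](C)S1 | intermediate
4 | (2,4-dimethoxyphenyl)methanol | COc1ccc(CO)c(OC)c1 | starting material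
5 | (2S,5S)-1-[(2,4-dimethoxyphenyl)methyl]-2,5-dimethylthiolan-1-ium tetrafluoroborate | C[C@H]1CC[C@H](C)[S+]1Cc1ccc(OC)cc1OC.F[B-](F)(F)F | intermediate
6 | 2-hydroxy-4-methoxybenzaldehyde | COc1ccc(C=O)c(O)c1 | starting material
7 | 2-(hydroxymethyl)-5-methoxyphenol | COc1ccc(CO)c(O)c1 | intermediate
8 | 5-methoxy-2-({[tri(propan-2-yl)silyl]oxy}methyl)phenol | COc1ccc(CO[Si](C(C)C)(C(C)C)C(C)C)c(O)c1 | intermediate
9 | {[4-methoxy-2-(oxan-2-yloxy)phenyl]methoxy}tri(propan-2-yl)silane (racemic at the acetal carbon) | COc1ccc(CO[Si](C(C)C)(C(C)C)C(C)C)c(OC2CCCCO2)c1 | intermediate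
10 | 3,5-dimethoxybenzaldehyde | COc1cc(C=O)cc(OC)c1 | starting material
11 | [6-methoxy-2-(oxan-2-yloxy)-3-({[tri(propan-2-yl)silyl]oxy}methyl)phenyl]lithium (not isolated) | COc1ccc(CO[Si](C(C)C)(C(C)C)C(C)C)c(OC2CCCCO2)c1[Li] | intermediate
12 | (3,5-dimethoxyphenyl)[6-methoxy-2-(oxan-2-yloxy)-3-({[tri(propan-2-yl)silyl]oxy}methyl)phenyl]methanol (racemic mixture of diastereomers) | COc1ccc(CO[Si](C(C)C)(C(C)C)C(C)C)c(OC2CCCCO2)c1C(O)c1cc(OC)cc(OC)c1 | intermediate
13 | 2-[(3,5-dimethoxyphenyl)(4-methylbenzenesulfonyl)methyl]-3-methoxy-6-({[tri(propan-2-yl)silyl]oxy}methyl)phenol (racemate) | COc1ccc(CO[Si](C(C)C)(C(C)C)C(C)C)c(O)c1C(c1cc(OC)cc(OC)c1)S(=O)(=O)c1ccc(C)cc1 | intermediate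
14 | 6-[(3,5-dimethoxyphenyl)methylidene]-5-methoxy-2-({[tri(propan-2-yl)silyl]oxy}methyl)cyclohexa-2,4-dien-1-one (ring B ortho-quinone methide, alkene geometry not fixed, not isolated) | COC1=CC=C(CO[Si](C(C)C)(C(C)C)C(C)C)C(=O)C1=Cc1cc(OC)cc(OC)c1 | intermediate
15 | (2,4-dimethoxyphenyl)[(2S,5S)-2,5-dimethylthiolan-1-ium-1-yl]methanide (not isolated) | C[C@H]1CC[C@H](C)[S+]1[CH-]c1ccc(OC)cc1OC | intermediate
16 | 2-{(1S,2R)-2-(2,4-dimethoxyphenyl)-1-(3,5-dimethoxyphenyl)-2-[(2S,5S)-2,5-dimethylthiolan-1-ium-1-yl]ethyl}-3-methoxy-6-({[tri(propan-2-yl)silyl]oxy}methyl)phenolate (betaine, not isolated) | CC(C)[Si](C(C)C)(C(C)C)OCc1ccc(OC)c(c1[O-])[C@H](c1cc(OC)cc(OC)c1)[C@H](c1ccc(OC)cc1OC)[S+]1[C@@H](C)CC[C@@H]1C | intermediate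
17 | {[(2S,3S)-2-(2,4-dimethoxyphenyl)-3-(3,5-dimethoxyphenyl)-4-methoxy-2,3-dihydro-1-benzofuran-7-yl]methoxy}tri(propan-2-yl)silane | CC(C)[Si](C(C)C)(C(C)C)OCc1ccc(OC)c2c1O[C@H](c1ccc(OC)cc1OC)[C@H]2c1cc(OC)cc(OC)c1 | intermediate
18 | [(2S,3S)-2-(2,4-dimethoxyphenyl)-3-(3,5-dimethoxyphenyl)-4-methoxy-2,3-dihydro-1-benzofuran-7-yl]methanol | OCc1ccc(OC)c2c1O[C@H](c1ccc(OC)cc1OC)[C@H]2c1cc(OC)cc(OC)c1 | intermediate
19 | (2S,5S)-1-{[(2S,3S)-2-(2,4-dimethoxyphenyl)-3-(3,5-dimethoxyphenyl)-4-methoxy-2,3-dihydro-1-benzofuran-7-yl]methyl}-2,5-dimethylthiolan-1-ium tetrafluoroborate | C[C@H]1CC[C@H](C)[S+]1Cc1ccc(OC)c2c1O[C@H](c1ccc(OC)cc1OC)[C@H]2c1cc(OC)cc(OC)c1.F[B-](F)(F)F | intermediate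
20 | 4-bromo-2,6-dimethoxybenzaldehyde | COc1cc(Br)cc(OC)c1C=O | starting material
21 | 4-bromo-2-hydroxy-6-methoxybenzaldehyde | COc1cc(Br)cc(O)c1C=O | intermediate
22 | [(E)-2-(4-methoxyphenyl)ethenyl]boronic acid | COc1ccc(/C=C/B(O)O)cc1 | starting material
23 | 2-hydroxy-6-methoxy-4-[(E)-2-(4-methoxyphenyl)ethenyl]benzaldehyde | COc1ccc(/C=C/c2cc(O)c(C=O)c(OC)c2)cc1 | intermediate
24 | 1-bromo-3,5-dimethoxybenzene | COc1cc(Br)cc(OC)c1 | starting material
25 | (3,5-dimethoxyphenyl)magnesium bromide (not isolated) | COc1cc(OC)cc([Mg]Br)c1 | intermediate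
26 | 2-[(3,5-dimethoxyphenyl)(hydroxy)methyl]-3-methoxy-5-[(E)-2-(4-methoxyphenyl)ethenyl]phenol (racemate) | COc1ccc(/C=C/c2cc(O)c(C(O)c3cc(OC)cc(OC)c3)c(OC)c2)cc1 | intermediate
27 | 2-[(3,5-dimethoxyphenyl)(4-methylbenzenesulfonyl)methyl]-3-methoxy-5-[(E)-2-(4-methoxyphenyl)ethenyl]phenol (racemate) | COc1ccc(/C=C/c2cc(O)c(C(c3cc(OC)cc(OC)c3)S(=O)(=O)c3ccc(C)cc3)c(OC)c2)cc1 | intermediate
28 | 6-[(3,5-dimethoxyphenyl)methylidene]-5-methoxy-3-[(E)-2-(4-methoxyphenyl)ethenyl]cyclohexa-2,4-dien-1-one (ring A ortho-quinone methide, exocyclic alkene geometry not fixed, not isolated) | COC1=CC(/C=C/c2ccc(OC)cc2)=CC(=O)C1=Cc1cc(OC)cc(OC)c1 | intermediate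
29 | [(2S,3S)-2-(2,4-dimethoxyphenyl)-3-(3,5-dimethoxyphenyl)-4-methoxy-2,3-dihydro-1-benzofuran-7-yl][(2S,5S)-2,5-dimethylthiolan-1-ium-1-yl]methanide (not isolated) | C[C@H]1CC[C@H](C)[S+]1[CH-]c1ccc(OC)c2c1O[C@H](c1ccc(OC)cc1OC)[C@H]2c1cc(OC)cc(OC)c1 | intermediate
30 | 2-{(1S,2R)-2-[(2S,3S)-2-(2,4-dimethoxyphenyl)-3-(3,5-dimethoxyphenyl)-4-methoxy-2,3-dihydro-1-benzofuran-7-yl]-1-(3,5-dimethoxyphenyl)-2-[(2S,5S)-2,5-dimethylthiolan-1-ium-1-yl]ethyl}-3-methoxy-5-[(E)-2-(4-methoxyphenyl)ethenyl]phenolate (betaine, not isolated) | COc1ccc(/C=C/c2cc([O-])c(c(OC)c2)[C@H](c2cc(OC)cc(OC)c2)[C@H](c2ccc(OC)c3c2O[C@H](c2ccc(OC)cc2OC)[C@H]3c2cc(OC)cc(OC)c2)[S+]2[C@@H](C)CC[C@@H]2C)cc1 | intermediate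
31 | (2S,3S)-2-[(2S,3S)-2-(2,4-dimethoxyphenyl)-3-(3,5-dimethoxyphenyl)-4-methoxy-2,3-dihydro-1-benzofuran-7-yl]-3-(3,5-dimethoxyphenyl)-4-methoxy-6-[(E)-2-(4-methoxyphenyl)ethenyl]-2,3-dihydro-1-benzofuran (nona-O-methylgnetumontanin B) | COc1ccc(/C=C/c2cc(OC)c3c(c2)O[C@H](c2ccc(OC)c4c2O[C@H](c2ccc(OC)cc2OC)[C@H]4c2cc(OC)cc(OC)c2)[C@H]3c2cc(OC)cc(OC)c2)cc1 | intermediate
32 | gnetumontanin B | Oc1ccc(/C=C/c2cc(O)c3c(c2)O[C@H](c2ccc(O)c4c2O[C@H](c2ccc(O)cc2O)[C@H]4c2cc(O)cc(O)c2)[C@H]3c2cc(O)cc(O)c2)cc1 | target

## Step count and least certain steps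

Total step count: 17. Longest linear sequence: 10 steps (steps 4 to 11, then 16 and 17).

**Step 9 (key step).** The most likely failures are these:
- incomplete facial discrimination by the thiolanium benzylide, since the model is carried over from aldehydes to a quinone methide;
- leakage through the other betaine diastereomer followed by SN1 closure, which would give the enantiomeric trans ring;
- loss of salt 5 by benzylation of the phenoxide or of the released sulfinate, because its benzyl group is strongly electron-rich.

Fallback: make the ring racemic and resolve. Starting from 13, the annulation is run under the same Cs2CO3 conditions with the achiral salt 1-[(2,4-dimethoxyphenyl)methyl]thiolan-1-ium tetrafluoroborate F1, prepared from 4, thiolane and HBF4·OEt2. This gives the racemic trans silyl ether F2. TBAF then gives the racemic trans alcohol F3, which is resolved by preparative chromatography on a chiral stationary phase. The (2R,3R) alcohol F4 is set aside and the route is rejoined at 18.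

**Step 16.** The ylide carbon of 29 is flanked by O1′ and carries a large ring system. Slow C–C bond formation would let the styryl-extended quinone methide 28 oligomerise or be attacked at the remote styryl terminus. A mismatch between the reagent and the existing stereocentres would lower the diastereoselectivity.

Fallback: attach the stilbene after the annulation. Starting from 21, addition of Grignard reagent 25 gives 5-bromo-2-[(3,5-dimethoxyphenyl)(hydroxy)methyl]-3-methoxyphenol F5, and p-TolSO2H converts it into the bromo sulfone F6. Annulation of F6 with 19 and Cs2CO3 gives the 6-bromo dihydrobenzofuran F7. Suzuki–Miyaura coupling of F7 with 22 (Pd(PPh3)4, K2CO3) rejoins the route at 31.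

**Step 17.** The Lewis acid may ionise the C2–O1 and C2′–O1′ bonds faster than it cleaves the methyl ethers, followed by elimination or bromide capture before reclosure. Cleavage of nine ethers may be incomplete, and the free nonaphenol may be lost to oxidation during isolation.

Fallback: cleave, acetylate, purify, then release. Starting from 31, the ethers are cleaved with BCl3 and n-Bu4NI in CH2Cl2 at −78 → 0 °C (iodide attacks the methyl groups at low temperature). The crude polyphenol is acetylated with Ac2O and pyridine to gnetumontanin B nonaacetate F8, which can be purified on silica. Mild methanolysis (NH4OAc, aqueous MeOH, rt) returns the route at 32.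

**Step 11.** HBF4 may protonate and open the C2′–O1′ ring ether, with capture of the C2′ cation by the sulfide, and the benzylic cation may alkylate another electron-rich ring.

Fallback: activate the alcohol under basic conditions. Starting from 18, MsCl and Et3N in CH2Cl2 at −20 °C give the benzylic chloride (2S,3S)-7-(chloromethyl)-2-(2,4-dimethoxyphenyl)-3-(3,5-dimethoxyphenyl)-4-methoxy-2,3-dihydro-1-benzofuran F9, used crude. Sulfide 3 and AgBF4 in CH2Cl2 at 0 °C then precipitate AgCl and rejoin the route at 19.

**Step 8.** The sulfinic acid may ionise the 2,4-dioxygenated benzylic silyl ether, losing the handle as a second sulfone, or the acetal may be cleaved incompletely.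

Fallback: separate the two events and lower the acid strength. Starting from 12, PPTS in MeOH at rt removes the acetal to give the free diol 2-[(3,5-dimethoxyphenyl)(hydroxy)methyl]-3-methoxy-6-({[tri(propan-2-yl)silyl]oxy}methyl)phenol F10. Then p-TolSO2Na with AcOH in CH2Cl2/H2O at rt adds sulfinate to the quinone methide formed under buffer conditions and rejoins the route at 13.

## Further compounds

F1 | step 9 | 1-[(2,4-dimethoxyphenyl)methyl]thiolan-1-ium tetrafluoroborate | COc1ccc(C[S+]2CCCC2)c(OC)c1.F[B-](F)(F)F
F2 | step 9 | racemic trans-{[2-(2,4-dimethoxyphenyl)-3-(3,5-dimethoxyphenyl)-4-methoxy-2,3-dihydro-1-benzofuran-7-yl]methoxy}tri(propan-2-yl)silane (both enantiomers shown) | CC(C)[Si](C(C)C)(C(C)C)OCc1ccc(OC)c2c1O[C@H](c1ccc(OC)cc1OC)[C@H]2c1cc(OC)cc(OC)c1.CC(C)[Si](C(C)C)(C(C)C)OCc1ccc(OC)c2c1O[C@@H](c1ccc(OC)cc1OC)[C@@H]2c1cc(OC)cc(OC)c1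
F3 | step 9 | racemic trans-[2-(2,4-dimethoxyphenyl)-3-(3,5-dimethoxyphenyl)-4-methoxy-2,3-dihydro-1-benzofuran-7-yl]methanol (both enantiomers shown) | OCc1ccc(OC)c2c1O[C@H](c1ccc(OC)cc1OC)[C@H]2c1cc(OC)cc(OC)c1.OCc1ccc(OC)c2c1O[C@@H](c1ccc(OC)cc1OC)[C@@H]2c1cc(OC)cc(OC)c1
F4 | step 9 | [(2R,3R)-2-(2,4-dimethoxyphenyl)-3-(3,5-dimethoxyphenyl)-4-methoxy-2,3-dihydro-1-benzofuran-7-yl]methanol | OCc1ccc(OC)c2c1O[C@@H](c1ccc(OC)cc1OC)[C@@H]2c1cc(OC)cc(OC)c1
F5 | step 16 | 5-bromo-2-[(3,5-dimethoxyphenyl)(hydroxy)methyl]-3-methoxyphenol (racemate) | COc1cc(Br)cc(O)c1C(O)c1cc(OC)cc(OC)c1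
F6 | step 16 | 5-bromo-2-[(3,5-dimethoxyphenyl)(4-methylbenzenesulfonyl)methyl]-3-methoxyphenol (racemate) | COc1cc(Br)cc(O)c1C(c1cc(OC)cc(OC)c1)S(=O)(=O)c1ccc(C)cc1
F7 | step 16 | (2S,3S)-6-bromo-2-[(2S,3S)-2-(2,4-dimethoxyphenyl)-3-(3,5-dimethoxyphenyl)-4-methoxy-2,3-dihydro-1-benzofuran-7-yl]-3-(3,5-dimethoxyphenyl)-4-methoxy-2,3-dihydro-1-benzofuran | Brc1cc(OC)c2c(c1)O[C@H](c1ccc(OC)c3c1O[C@H](c1ccc(OC)cc1OC)[C@H]3c1cc(OC)cc(OC)c1)[C@H]2c1cc(OC)cc(OC)c1
F8 | step 17 | gnetumontanin B nonaacetate | CC(=O)Oc1ccc(/C=C/c2cc(OC(C)=O)c3c(c2)O[C@H](c2ccc(OC(C)=O)c4c2O[C@H](c2ccc(OC(C)=O)cc2OC(C)=O)[C@H]4c2cc(OC(C)=O)cc(OC(C)=O)c2)[C@H]3c2cc(OC(C)=O)cc(OC(C)=O)c2)cc1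
F9 | step 11 | (2S,3S)-7-(chloromethyl)-2-(2,4-dimethoxyphenyl)-3-(3,5-dimethoxyphenyl)-4-methoxy-2,3-dihydro-1-benzofuran | ClCc1ccc(OC)c2c1O[C@H](c1ccc(OC)cc1OC)[C@H]2c1cc(OC)cc(OC)c1
F10 | step 8 | 2-[(3,5-dimethoxyphenyl)(hydroxy)methyl]-3-methoxy-6-({[tri(propan-2-yl)silyl]oxy}methyl)phenol (racemate) | COc1ccc(CO[Si](C(C)C)(C(C)C)C(C)C)c(O)c1C(O)c1cc(OC)cc(OC)c1
A1 | alternative 1 | methyl 2-diazo-2-{2-[(3-(1-diazo-2-methoxy-2-oxoethyl)-2-[(2,4-dimethoxyphenyl)methoxy]-4-methoxyphenyl)methoxy]-6-methoxy-4-[(E)-2-(4-methoxyphenyl)ethenyl]phenyl}acetate | COc1ccc(/C=C/c2cc(OC)c(C(=[N+]=[N-])C(=O)OC)c(c2)OCc2ccc(OC)c(C(=[N+]=[N-])C(=O)OC)c2OCc2ccc(OC)cc2OC)cc1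
A2 | alternative 1 | methyl (2S,3S)-2-[(2S,3S)-2-(2,4-dimethoxyphenyl)-4-methoxy-3-(methoxycarbonyl)-2,3-dihydro-1-benzofuran-7-yl]-4-methoxy-6-[(E)-2-(4-methoxyphenyl)ethenyl]-2,3-dihydro-1-benzofuran-3-carboxylate (both rings trans) | COc1ccc(/C=C/c2cc(OC)c3c(c2)O[C@H](c2ccc(OC)c4c2O[C@H](c2ccc(OC)cc2OC)[C@H]4C(=O)OC)[C@H]3C(=O)OC)cc1
A3 | alternative 2 | 3-[(E)-2-(4-methoxyphenyl)ethenyl]cyclobut-2-en-1-one | COc1ccc(/C=C/C2=CC(=O)C2)cc1
A4 | alternative 2 | siloxyalkyne: the tri(propan-2-yl)silyl ynol ether whose alkyne carries the CH(3,5-dimethoxyphenyl)–CH(OSi(CH3)2C(CH3)3) chain attached to C7 of the (2S,3S) outer dihydrobenzofuran | CC(C)[Si](C(C)C)(C(C)C)OC#C[C@H](c1cc(OC)cc(OC)c1)[C@@H](O[Si](C)(C)C(C)(C)C)c1ccc(OC)c2c1O[C@H](c1ccc(OC)cc1OC)[C@H]2c1cc(OC)cc(OC)c1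
A5 | alternative 2 | ring A resorcinol mono(triisopropylsilyl) ether with the C3 and C2 side chain between the two oxygens and the (E)-4-methoxystyryl group para to it | COc1ccc(/C=C/c2cc(O)c([C@H](c3cc(OC)cc(OC)c3)[C@@H](O[Si](C)(C)C(C)(C)C)c3ccc(OC)c4c3O[C@H](c3ccc(OC)cc3OC)[C@H]4c3cc(OC)cc(OC)c3)c(O[Si](C(C)C)(C(C)C)C(C)C)c2)cc1
A6 | alternative 3 | (2S)-2-[(2S,3S)-2-(2,4-dimethoxyphenyl)-3-(3,5-dimethoxyphenyl)-4-methoxy-2,3-dihydro-1-benzofuran-7-yl]-5-methoxy-4-oxo-3,4-dihydro-2H-1-benzopyran-7-yl trifluoromethanesulfonate | COc1cc(OS(=O)(=O)C(F)(F)F)cc2c1C(=O)C[C@@H](c1ccc(OC)c3c1O[C@H](c1ccc(OC)cc1OC)[C@H]3c1cc(OC)cc(OC)c1)O2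
A7 | alternative 3 | methyl (2S,3S)-2-[(2S,3S)-2-(2,4-dimethoxyphenyl)-3-(3,5-dimethoxyphenyl)-4-methoxy-2,3-dihydro-1-benzofuran-7-yl]-4-methoxy-6-[(trifluoromethanesulfonyl)oxy]-2,3-dihydro-1-benzofuran-3-carboxylate | FC(F)(F)S(=O)(=O)Oc1cc(OC)c2c(c1)O[C@H](c1ccc(OC)c3c1O[C@H](c1ccc(OC)cc1OC)[C@H]3c1cc(OC)cc(OC)c1)[C@H]2C(=O)OC
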